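**Plan**

1. Retrosynthesis: with the two unsaturated lactones unmasked last, the cyclopentane is cut between its two quaternary carbons, the CO2H-bearing carbon and the spiro carbon of the γ-lactone. This bond joins the α-carbons of two acyl groups (acid C=O and spirolactone C=O, a succinate-type 1,4-dicarbonyl unit), so both ends are enolate carbons of like polarity that can be united by oxidation.
2. Further cuts: the two ring CH2–C(α) bonds (enolate alkylations with primary triflates), the ring CH–carbinol bond (Evans syn-aldol), the dihydropyranone ring (hetero-Diels–Alder reaction) and the butenolide C3=C4 bond (ring-closing metathesis).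
3. Forward order of rings: butenolide (step 4, then carried as a silyl lactol ether); spirolactone ring (bought as a chiral menthyl acetal); dihydropyran (step 13, carried as a methyl acetal); cyclopentane last (step 16). Both lactol ethers are then re-oxidised and the acid-labile groups removed.
4. Stereochemistry: butenolide C-5 from (S)-1,2-epoxyoctane; ring CH and carbinol from the aldol; pyranone C-6 from the catalyst-controlled cycloaddition; spiro carbon by bond formation anti to the menthyloxy acetal; carboxyl-bearing carbon by the metal-bridged syn union of the two enolates.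
5. The two α-CH centres of the cyclisation precursor are planar in the bis-enolate, so all of its diastereomers funnel into one cyclopentane.

Key step: step 16

Assumption: the hemiacetal carbon of the hydroxy-lactone equilibrates through the open aldehyde–acid form and settles as the (S)-epimer drawn (OH trans to the bond from the spiro carbon to the carboxyl-bearing carbon), so it is not controlled separately.

Abbreviations: TBS = tert-butyldimethylsilyl; PMB = 4-methoxybenzyl; Men = 2-isopropyl-5-methylcyclohexyl, from menthol.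

**Route**

Step 1
Reactants: 1 (2S)-2-hexyloxirane [(S)-1,2-epoxyoctane]; 2 trimethylsulfonium iodide
Product: 3 (3S)-non-1-en-3-ol
Conditions: 2 (3 equiv), n-BuLi (3 equiv), THF, −10 °C to rt
Reagents that add atoms: none
Why: The sulfonium ylide (Corey–Chaykovsky type) opens the epoxide at its CH2 terminus and a second equivalent eliminates Me2S from the β-sulfonium alkoxide, a one-carbon epoxide-to-allylic-alcohol homologation that leaves the carbinol stereocentre untouched.

Step 2
Reactants: 4 itaconic anhydride; 5 tert-butanol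
Product: 6 4-tert-butoxy-2-methylidene-4-oxobutanoic acid
Conditions: t-BuOH (excess), toluene, 80 °C, no base
Reagents that add atoms: none
Why: Alcoholysis of itaconic anhydride occurs at the non-conjugated, less hindered carbonyl (regioselective anhydride opening), and omitting base avoids isomerisation to the citraconate.

Step 3
Reactants: 3 (3S)-non-1-en-3-ol; 6 4-tert-butoxy-2-methylidene-4-oxobutanoic acid
Product: 7 4-tert-butyl 1-[(3S)-non-1-en-3-yl] 2-methylidenebutanedioate
Conditions: DCC, DMAP (5 mol %), CH2Cl2, 0 °C to rt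
Reagents that add atoms: none
Why: Steglich esterification acylates the secondary allylic alcohol with retention at the carbinol carbon.

Step 4
Reactants: 7 diene diester
Product: 8 tert-butyl 2-[(5S)-5-hexyl-2-oxo-2,5-dihydrofuran-3-yl]acetate
Conditions: Grubbs second-generation catalyst (5 mol %), CH2Cl2, 40 °C
Reagents that add atoms: none
Why: Ring-closing metathesis of the allylic ester with the 1,1-disubstituted acrylate gives the 3,5-disubstituted butenolide with loss of ethene; the stereocentre is not involved.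

Step 5
Reactants: 8 butenolide ester
Product: 10 tert-butyl 2-[(5S)-2-(TBS-oxy)-5-hexyl-2,5-dihydrofuran-3-yl]acetate (both anomers), via lactol 9 (not isolated)
Conditions: DIBAL-H (1.1 equiv), CH2Cl2, −78 °C; Rochelle salt work-up; then TBSCl, imidazole, DMF, 0 °C
Reagents that add atoms: tert-butyldimethylsilyl chloride, CC(C)(C)[Si](C)(C)Cl
Why: DIBAL-H reduces the butenolide carbonyl to the lactol faster than the hindered tert-butyl ester, and silylation of the anomeric OH (lactone-to-lactol reduction, silyl acetal formation) removes the C5–H acidity that the butenolide would show in the later enolate steps.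

Step 6
Reactants: 11 5-(Men-oxy)furan-2(5H)-one
Product: 12 5-(Men-oxy)dihydrofuran-2(3H)-one
Conditions: H2 (1 atm), 10 % Pd/C, EtOAc, rt
Reagents that add atoms: none
Why: Heterogeneous hydrogenation saturates the C=C bond without touching the acetal stereocentre.

Step 7
Reactants: 13 3-[(4-methoxybenzyl)oxy]propanoic acid; 14 (4S)-4-benzyl-1,3-oxazolidin-2-one
Product: 16 (4S)-4-benzyl-3-{3-[(4-methoxybenzyl)oxy]propanoyl}-1,3-oxazolidin-2-one, via mixed pivalic anhydride 15 (not isolated)
Conditions: PivCl, Et3N, THF, −20 °C; then LiCl, 14, −20 °C to rt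
Reagents that add atoms: none
Why: N-Acylation of the oxazolidinone by the mixed anhydride is the standard attachment of an Evans auxiliary.

Step 8
Reactants: 16 N-acyl oxazolidinone; 17 acrolein
Product: 19 (4S)-4-benzyl-3-[(2S,3R)-3-hydroxy-2-{[(4-methoxybenzyl)oxy]methyl}pent-4-enoyl]-1,3-oxazolidin-2-one, via boron enolate 18 (not isolated)
Conditions: Bu2BOTf, i-Pr2NEt, CH2Cl2, −78 to 0 °C; 17, −78 °C; then pH 7 buffer, H2O2, MeOH
Reagents that add atoms: none
Why: Evans syn-aldol: the (Z)-boron enolate reacts through a Zimmerman–Traxler chair on the face away from the benzyl group and sets the (2S,3R) pair that becomes the ring CH and the carbinol.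

Step 9
Reactants: 19 aldol adduct
Product: 20 TBS ether of 19
Conditions: TBSOTf, 2,6-lutidine, CH2Cl2, −78 to 0 °C
Reagents that add atoms: tert-butyldimethylsilyl triflate, CC(C)(C)[Si](C)(C)OS(=O)(=O)C(F)(F)F
Why: Silylation of the aldol hydroxyl blocks retro-aldol cleavage and protects the carbinol until step 17.

Step 10
Reactants: 20 silylated aldol adduct
Product: 21 (2S,3R)-3-(TBS-oxy)-2-{[(4-methoxybenzyl)oxy]methyl}pent-4-en-1-ol
Conditions: LiBH4, MeOH (1 equiv), Et2O, 0 °C
Reagents that add atoms: none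
Why: Reductive removal of the N-acyl oxazolidinone gives the primary alcohol without epimerisation and returns the auxiliary.

Step 11
Reactants: 21 primary alcohol; 12 5-(Men-oxy)dihydrofuran-2(3H)-one
Product: 24 3-[(2S,3R)-3-(TBS-oxy)-2-{[(4-methoxybenzyl)oxy]methyl}pent-4-en-1-yl]-5-(Men-oxy)dihydrofuran-2(3H)-one (C-3 epimers), via triflate 22 (not isolated), via lithium lactone enolate 23 (not isolated)
Conditions: (a) 21, Tf2O, 2,6-lutidine, CH2Cl2, −78 °C; (b) 12, LDA, THF, −78 °C; cold 22 added, −78 to −40 °C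
Reagents that add atoms: none
Why: C-Alkylation of the lactone lithium enolate by the primary triflate joins the first ring CH2 to the future spiro carbon; the new α-centre need not be controlled because step 16 erases it.

Step 12
Reactants: 24 alkylated lactone
Product: 25 (2S,3S)-2-(TBS-oxy)-4-[(4-methoxybenzyl)oxy]-3-{[5-(Men-oxy)-2-oxooxolan-3-yl]methyl}butanal
Conditions: OsO4 (2 mol %), NaIO4 (4 equiv), 2,6-lutidine, dioxane/H2O 3:1, rt
Reagents that add atoms: sodium periodate, [Na+].[O-]I(=O)(=O)=O; osmium tetroxide (oxygen carrier), O=[Os](=O)(=O)=O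
Why: Lemieux–Johnson cleavage of the only alkene present turns the vinyl group into the α-silyloxy aldehyde, with lutidine suppressing epimerisation.

Step 13
Reactants: 25 aldehyde; 26 (E)-1-methoxybuta-1,3-diene
Product: 27 3-[(2S,3S)-3-(TBS-oxy)-3-[(2S,6R)-6-methoxy-3,6-dihydro-2H-pyran-2-yl]-2-{[(4-methoxybenzyl)oxy]methyl}propyl]-5-(Men-oxy)dihydrofuran-2(3H)-one
Conditions: chiral tridentate Schiff-base chromium(III) chloride catalyst (5 mol %, the enantiomer that delivers the diene to the aldehyde Si face), 4 Å MS, t-BuOMe, rt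
Reagents that add atoms: none
Why: Catalyst-controlled hetero-Diels–Alder reaction builds the pyranone ring in masked form; the catalyst sets the new pyran C-2 as (S) and the endo mode gives the cis methyl acetal.

Step 14
Reactants: 27 PMB ether
Product: 28 primary alcohol (27 with CH2OPMB replaced by CH2OH)
Conditions: DDQ (1.2 equiv), CH2Cl2/pH 7 buffer 10:1, 0 °C
Reagents that add atoms: none
Why: Oxidative PMB cleavage; at 0 °C the electron-rich benzyl ether reacts far faster than the allylic acetal C–H bonds.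

Step 15
Reactants: 28 primary alcohol; 10 silyl lactol ether ester
Product: 31 tert-butyl (4S,5S)-5-(TBS-oxy)-2-[(5S)-2-(TBS-oxy)-5-hexyl-2,5-dihydrofuran-3-yl]-5-[(2S,6R)-6-methoxy-3,6-dihydro-2H-pyran-2-yl]-4-{[5-(Men-oxy)-2-oxooxolan-3-yl]methyl}pentanoate (epimers at C-2 and at lactone C-3), via triflate 29 (not isolated), via lithium ester enolate 30 (not isolated)
Conditions: (a) 28, Tf2O, 2,6-lutidine, CH2Cl2, −78 °C; (b) 10 (2 equiv), LDA, THF/DMPU, −78 °C; cold 29 added, −78 to −50 °C
Reagents that add atoms: none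
Why: The lithium dienolate of the tert-butyl ester is alkylated at its α-carbon by the primary triflate (enolate alkylation); the lactol ether has no acidic C–H and the new stereocentre is again irrelevant.

Step 16
Reactants: 31 cyclisation precursor (mixture of diastereomers)
Product: 33 tert-butyl 6-[(5S)-2-(TBS-oxy)-5-hexyl-2,5-dihydrofuran-3-yl]-8-{(S)-(TBS-oxy)[(2S,6R)-6-methoxy-3,6-dihydro-2H-pyran-2-yl]methyl}-3-(Men-oxy)-1-oxo-2-oxaspiro[4.4]nonane-6-carboxylate (cyclopentane stereocentres arranged as in the target), via dilithium bis-enolate 32 (not isolated)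
Conditions: LDA (2.3 equiv), THF (0.01 M), −78 °C, 1 h; then copper(II) 2-ethylhexanoate (2.5 equiv), −78 to −20 °C
Reagents that add atoms: none
Why: LDA turns the ester α-CH and the lactone α-CH into a dilithium bis-enolate whose two nucleophilic carbons are 1,5-related; Cu(II) oxidises one enolate to a copper-bound α-acyl radical, which attacks the carbon of the other enolate in a 5-exo-trig closure, and a second Cu(II) removes the remaining electron to give the 1,4-dicarbonyl bond between two new quaternary carbons. The closest known reaction types are the intramolecular oxidative coupling of diester dienolates to cyclic 1,2-diesters and the Cu(II)- or Fe(III)-mediated enolate heterocoupling. The spiro carbon is controlled by the acetal carbon of the lactone, with 11 taken from the enantiomeric series that gives the (S) spiro centre of 33: the bond forms on the enolate face anti to the menthyloxy group (1,3-induction as in alkylations of γ-substituted butyrolactone enolates), which is also the closure that keeps the side chain on the pre-set ring CH pseudo-equatorial. The ester-bearing carbon is controlled by the metal bridge between the two enolate oxygens, which holds the two O–C=C units syn so that CO2t-Bu ends cis to the lactone carbonyl and the bulky dihydrofuranyl group eclipses only the lactone CH2. The step needs C–C coupling at the α-carbons in preference to dimerisation, disproportionation or γ-coupling of the dienolate; high dilution, the 1,5-relationship of the two carbons and the absence of any other acidic C–H (both unsaturated lactones are lactol ethers here) secure this, and since both α-stereocentres of 31 are erased on enolisation every diastereomer converges on 33.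

Step 17
Reactants: 33 protected spirocycle
Product: 35 butenolide (33 with the dihydrofuran silyl acetal oxidised to the 2(5H)-furanone and the carbinol OH free), via lactol 34 (not isolated)
Conditions: TBAF (4 equiv), AcOH (4 equiv), THF, 0 °C to rt; then activated MnO2 (20 equiv), CH2Cl2, rt
Reagents that add atoms: none
Why: Fluoride removes the anomeric and the secondary TBS groups, and MnO2 oxidises the freed allylic lactol to the butenolide under neutral conditions before it can lose water, while the saturated carbinol and the methyl acetal are inert.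

Step 18
Reactants: 35 butenolide with pyran methyl acetal
Product: 37 tert-butyl ester and menthyl acetal of the target, via pyran lactol 36 (not isolated)
Conditions: PPTS (0.2 equiv), acetone/H2O 10:1, rt; then activated MnO2, CH2Cl2, rt
Reagents that add atoms: water, O
Why: The allylic methyl acetal hydrolyses under mild acid much faster than the acyl-deactivated menthyl pseudo-ester or the tert-butyl ester, and MnO2 oxidises the allylic lactol to the 5,6-dihydropyran-2-one.

Step 19
Reactants: 37 protected target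
Product: 38 target
Conditions: TFA/CH2Cl2/H2O 10:10:1, 0 °C to rt
Reagents that add atoms: water, O
Why: Aqueous acid cleaves the tert-butyl ester with loss of isobutene and hydrolyses the menthyl pseudo-ester to the hydroxy-lactone, whose hemiacetal carbon settles as in the target; both unsaturated lactones are stable to acid.

**Compound list**

1 | (2S)-2-hexyloxirane | CCCCCC[C@H]1CO1 | starting material
2 | trimethylsulfonium iodide | C[S+](C)C.[I-] | starting material
3 | (3S)-non-1-en-3-ol | CCCCCC[C@H](O)C=C | intermediate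
4 | itaconic anhydride | C=C1CC(=O)OC1=O | starting material
5 | tert-butanol | CC(C)(C)O | starting material
6 | 4-tert-butoxy-2-methylidene-4-oxobutanoic acid | C=C(CC(=O)OC(C)(C)C)C(=O)O | intermediate
7 | 4-tert-butyl 1-[(3S)-non-1-en-3-yl] 2-methylidenebutanedioate | CCCCCC[C@H](OC(=O)C(=C)CC(=O)OC(C)(C)C)C=C | intermediate
8 | tert-butyl 2-[(5S)-5-hexyl-2-oxo-2,5-dihydrofuran-3-yl]acetate | CCCCCC[C@H]1C=C(CC(=O)OC(C)(C)C)C(=O)O1 | intermediate
9 | tert-butyl 2-[(5S)-5-hexyl-2-hydroxy-2,5-dihydrofuran-3-yl]acetate (anomers) | CCCCCC[C@H]1C=C(CC(=O)OC(C)(C)C)C(O)O1 | intermediate (not isolated)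
10 | tert-butyl 2-[(5S)-2-(TBS-oxy)-5-hexyl-2,5-dihydrofuran-3-yl]acetate (anomers) | CCCCCC[C@H]1C=C(CC(=O)OC(C)(C)C)C(O[Si](C)(C)C(C)(C)C)O1 | intermediate
11 | 5-(menthyloxy)furan-2(5H)-one (one enantiomer of the usual crystalline diastereomer; configuration of the menthyl acetal not encoded in this or later SMILES) | O=C1C=CC(OC2CC(C)CCC2C(C)C)O1 | starting material
12 | 5-(menthyloxy)dihydrofuran-2(3H)-one | O=C1CCC(OC2CC(C)CCC2C(C)C)O1 | intermediate
13 | 3-[(4-methoxybenzyl)oxy]propanoic acid | COc1ccc(COCCC(=O)O)cc1 | starting material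
14 | (4S)-4-benzyl-1,3-oxazolidin-2-one | O=C1N[C@@H](Cc2ccccc2)CO1 | starting material
15 | mixed anhydride of 13 with pivalic acid | COc1ccc(COCCC(=O)OC(=O)C(C)(C)C)cc1 | intermediate (not isolated)
16 | (4S)-4-benzyl-3-{3-[(4-methoxybenzyl)oxy]propanoyl}-1,3-oxazolidin-2-one | COc1ccc(COCCC(=O)N2[C@@H](Cc3ccccc3)COC2=O)cc1 | intermediate
17 | acrolein | C=CC=O | starting material
18 | (Z)-dibutylboron enolate of 16 | COc1ccc(COC/C=C(\OB(CCCC)CCCC)N2[C@@H](Cc3ccccc3)COC2=O)cc1 | intermediate (not isolated)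
19 | (4S)-4-benzyl-3-[(2S,3R)-3-hydroxy-2-{[(4-methoxybenzyl)oxy]methyl}pent-4-enoyl]-1,3-oxazolidin-2-one | COc1ccc(COC[C@@H]([C@H](O)C=C)C(=O)N2[C@@H](Cc3ccccc3)COC2=O)cc1 | intermediate
20 | TBS ether of 19 | COc1ccc(COC[C@@H]([C@H](O[Si](C)(C)C(C)(C)C)C=C)C(=O)N2[C@@H](Cc3ccccc3)COC2=O)cc1 | intermediate
21 | (2S,3R)-3-(TBS-oxy)-2-{[(4-methoxybenzyl)oxy]methyl}pent-4-en-1-ol | COc1ccc(COC[C@@H]([C@H](O[Si](C)(C)C(C)(C)C)C=C)CO)cc1 | intermediate
22 | triflate of 21 | COc1ccc(COC[C@@H]([C@H](O[Si](C)(C)C(C)(C)C)C=C)COS(=O)(=O)C(F)(F)F)cc1 | intermediate (not isolated)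
23 | lithium enolate of 12 | [Li]OC1=CCC(OC2CC(C)CCC2C(C)C)O1 | intermediate (not isolated)
24 | 3-[(2S,3R)-3-(TBS-oxy)-2-(PMB-oxymethyl)pent-4-en-1-yl]-5-(Men-oxy)dihydrofuran-2(3H)-one, C-3 epimers | COc1ccc(COC[C@@H]([C@H](O[Si](C)(C)C(C)(C)C)C=C)CC2CC(OC3CC(C)CCC3C(C)C)OC2=O)cc1 | intermediate
25 | (2S,3S)-2-(TBS-oxy)-4-(PMB-oxy)-3-{[5-(Men-oxy)-2-oxooxolan-3-yl]methyl}butanal | COc1ccc(COC[C@@H]([C@H](O[Si](C)(C)C(C)(C)C)C=O)CC2CC(OC3CC(C)CCC3C(C)C)OC2=O)cc1 | intermediate
26 | (E)-1-methoxybuta-1,3-diene | CO/C=C/C=C | starting material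
27 | 3-[(2S,3S)-3-(TBS-oxy)-3-[(2S,6R)-6-methoxy-3,6-dihydro-2H-pyran-2-yl]-2-(PMB-oxymethyl)propyl]-5-(Men-oxy)dihydrofuran-2(3H)-one | COc1ccc(COC[C@@H]([C@H](O[Si](C)(C)C(C)(C)C)[C@@H]2CC=C[C@H](OC)O2)CC2CC(OC3CC(C)CCC3C(C)C)OC2=O)cc1 | intermediate
28 | 3-[(2S,3S)-3-(TBS-oxy)-2-(hydroxymethyl)-3-[(2S,6R)-6-methoxy-3,6-dihydro-2H-pyran-2-yl]propyl]-5-(Men-oxy)dihydrofuran-2(3H)-one | OC[C@@H]([C@H](O[Si](C)(C)C(C)(C)C)[C@@H]1CC=C[C@H](OC)O1)CC1CC(OC2CC(C)CCC2C(C)C)OC1=O | intermediate
29 | triflate of 28 | FC(F)(F)S(=O)(=O)OC[C@@H]([C@H](O[Si](C)(C)C(C)(C)C)[C@@H]1CC=C[C@H](OC)O1)CC1CC(OC2CC(C)CCC2C(C)C)OC1=O | intermediate (not isolated)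
30 | lithium dienolate of 10 | CCCCCC[C@H]1C=C(C=C(O[Li])OC(C)(C)C)C(O[Si](C)(C)C(C)(C)C)O1 | intermediate (not isolated)
31 | tert-butyl (4S,5S)-5-(TBS-oxy)-2-[(5S)-2-(TBS-oxy)-5-hexyl-2,5-dihydrofuran-3-yl]-5-[(2S,6R)-6-methoxy-3,6-dihydro-2H-pyran-2-yl]-4-{[5-(Men-oxy)-2-oxooxolan-3-yl]methyl}pentanoate, epimers at C-2 and lactone C-3 | CCCCCC[C@H]1C=C(C(C[C@@H]([C@H](O[Si](C)(C)C(C)(C)C)[C@@H]2CC=C[C@H](OC)O2)CC2CC(OC3CC(C)CCC3C(C)C)OC2=O)C(=O)OC(C)(C)C)C(O[Si](C)(C)C(C)(C)C)O1 | intermediate
32 | dilithium bis-enolate of 31 | CCCCCC[C@H]1C=C(C(C[C@@H]([C@H](O[Si](C)(C)C(C)(C)C)[C@@H]2CC=C[C@H](OC)O2)CC2=C(O[Li])OC(OC3CC(C)CCC3C(C)C)C2)=C(O[Li])OC(C)(C)C)C(O[Si](C)(C)C(C)(C)C)O1 | intermediate (not isolated)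
33 | tert-butyl 6-[(5S)-2-(TBS-oxy)-5-hexyl-2,5-dihydrofuran-3-yl]-8-{(S)-(TBS-oxy)[(2S,6R)-6-methoxy-3,6-dihydro-2H-pyran-2-yl]methyl}-3-(Men-oxy)-1-oxo-2-oxaspiro[4.4]nonane-6-carboxylate, (5S,8S), C-6 arranged as in the target | CCCCCC[C@H]1C=C([C@]2(C(=O)OC(C)(C)C)C[C@@H]([C@H](O[Si](C)(C)C(C)(C)C)[C@@H]3CC=C[C@H](OC)O3)C[C@]23CC(OC4CC(C)CCC4C(C)C)OC3=O)C(O[Si](C)(C)C(C)(C)C)O1 | intermediate
34 | 33 with both TBS groups removed (dihydrofuranol lactol, free carbinol) | CCCCCC[C@H]1C=C([C@]2(C(=O)OC(C)(C)C)C[C@@H]([C@H](O)[C@@H]3CC=C[C@H](OC)O3)C[C@]23CC(OC4CC(C)CCC4C(C)C)OC3=O)C(O)O1 | intermediate (not isolated)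
35 | tert-butyl (5S,6S,8S)-6-[(5S)-5-hexyl-2-oxo-2,5-dihydrofuran-3-yl]-8-{(S)-hydroxy[(2S,6R)-6-methoxy-3,6-dihydro-2H-pyran-2-yl]methyl}-3-(Men-oxy)-1-oxo-2-oxaspiro[4.4]nonane-6-carboxylate | CCCCCC[C@H]1C=C([C@]2(C(=O)OC(C)(C)C)C[C@@H]([C@H](O)[C@@H]3CC=C[C@H](OC)O3)C[C@]23CC(OC4CC(C)CCC4C(C)C)OC3=O)C(=O)O1 | intermediate
36 | 35 with the pyran methyl acetal hydrolysed to the lactol | CCCCCC[C@H]1C=C([C@]2(C(=O)OC(C)(C)C)C[C@@H]([C@H](O)[C@@H]3CC=CC(O)O3)C[C@]23CC(OC4CC(C)CCC4C(C)C)OC3=O)C(=O)O1 | intermediate (not isolated)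
37 | tert-butyl (5S,6S,8S)-6-[(5S)-5-hexyl-2-oxo-2,5-dihydrofuran-3-yl]-8-{(S)-hydroxy[(2S)-6-oxo-3,6-dihydro-2H-pyran-2-yl]methyl}-3-(Men-oxy)-1-oxo-2-oxaspiro[4.4]nonane-6-carboxylate | CCCCCC[C@H]1C=C([C@]2(C(=O)OC(C)(C)C)C[C@@H]([C@H](O)[C@@H]3CC=CC(=O)O3)C[C@]23CC(OC4CC(C)CCC4C(C)C)OC3=O)C(=O)O1 | intermediate
38 | (3S,5S,6S,8S)-6-[(5S)-5-hexyl-2-oxo-2,5-dihydrofuran-3-yl]-3-hydroxy-8-{(S)-hydroxy[(2S)-6-oxo-3,6-dihydro-2H-pyran-2-yl]methyl}-1-oxo-2-oxaspiro[4.4]nonane-6-carboxylic acid | CCCCCC[C@H]1C=C([C@]2(C(=O)O)C[C@@H]([C@H](O)[C@@H]3CC=CC(=O)O3)C[C@]23C[C@@H](O)OC3=O)C(=O)O1 | target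

**Count and risks**

Total steps: 19. Longest linear sequence: 13 steps (steps 7–19, from 13 and 14).

Most likely to fail:

Step 16. Bond formation between two fully substituted enolate carbons may be slow, so that the copper-bound radical disproportionates or is reduced back, and the face of the ester enolate may be poorly discriminated. Fallback: a silicon template. Starting from 31, the bis-enolate 32 is trapped with dichlorodiisopropylsilane to give the cyclic diisopropylsilylene bis(ketene acetal) F1, in which one silicon holds both enolate oxygens on the same side. One-electron oxidation of this silyl bis-enol ether with ceric ammonium nitrate and NaHCO3 in MeCN at −10 °C forms the same C–C bond, now necessarily with the two carbonyls cis, and loss of silicon returns the route at 33.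

Step 15. Alkylation of the hindered dienolate by the β-branched triflate may be slow enough for proton transfer to the lactone α-CH or for ring opening of the dienolate by vinylogous β-elimination. Fallback: aldol addition followed by deoxygenation. Starting from 28, Dess–Martin periodinane gives the aldehyde F2. The lithium enolate 30 adds to it within minutes at −78 °C to give the β-hydroxy ester F3. 1,1'-Thiocarbonyldiimidazole converts this into the thiocarbonylimidazolide F4, and Barton–McCombie deoxygenation (Bu3SnH, AIBN, toluene, 80 °C) returns the route at 31.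

Step 17. The free 2,5-dihydrofuran-2-ol may lose water and aromatise to the furan, destroying C-5, before it is oxidised. Fallback: oxidation without freeing the lactol. Starting from 33, excess DDQ in 1,2-dichloroethane/pH 7 buffer at 60 °C abstracts the hydride of both allylic acetal carbons; loss of the silyl and methyl groups gives the bis-lactone F5 (butenolide and dihydropyranone formed together, carbinol still silylated). HF·pyridine in THF then removes the remaining TBS ether and the route is rejoined at 37.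

**Further compounds**

F1 | step 16 | cyclic diisopropylsilylene bis(ketene acetal) of 31 | CCCCCC[C@H]1C=C(C2=C(OC(C)(C)C)O[Si](C(C)C)(C(C)C)OC3=C(C[C@@H](C2)[C@H](O[Si](C)(C)C(C)(C)C)[C@@H]4CC=C[C@H](OC)O4)CC(OC5CC(C)CCC5C(C)C)O3)C(O[Si](C)(C)C(C)(C)C)O1
F2 | step 15 | aldehyde from 28 (CH2OH oxidised to CHO) | O=C[C@@H]([C@H](O[Si](C)(C)C(C)(C)C)[C@@H]1CC=C[C@H](OC)O1)CC1CC(OC2CC(C)CCC2C(C)C)OC1=O
F3 | step 15 | β-hydroxy ester (aldol adduct of 30 with F2; 3-hydroxy derivative of 31) | CCCCCC[C@H]1C=C(C(C(O)[C@@H]([C@H](O[Si](C)(C)C(C)(C)C)[C@@H]2CC=C[C@H](OC)O2)CC2CC(OC3CC(C)CCC3C(C)C)OC2=O)C(=O)OC(C)(C)C)C(O[Si](C)(C)C(C)(C)C)O1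
F4 | step 15 | O-(imidazol-1-ylthiocarbonyl) derivative of F3 | CCCCCC[C@H]1C=C(C(C(OC(=S)n2ccnc2)[C@@H]([C@H](O[Si](C)(C)C(C)(C)C)[C@@H]2CC=C[C@H](OC)O2)CC2CC(OC3CC(C)CCC3C(C)C)OC2=O)C(=O)OC(C)(C)C)C(O[Si](C)(C)C(C)(C)C)O1
F5 | step 17 | carbinol TBS ether of 37 | CCCCCC[C@H]1C=C([C@]2(C(=O)OC(C)(C)C)C[C@@H]([C@H](O[Si](C)(C)C(C)(C)C)[C@@H]3CC=CC(=O)O3)C[C@]23CC(OC4CC(C)CCC4C(C)C)OC3=O)C(=O)O1
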